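All runs stem from a simulated flask with made-up constants; scatter was added.

The product of the elm flask, J plus X, gained 1 percentage point of the charge between 60.0 min and 80.0 min, yet X went on rising, so I reckoned from both ends.

- elm: G 0.061 M; E 0.061 M; L 0.0671 M; D 0.16 mM; the very flask that is asked about, followed so far
- flask: G 0.061 M; L 0.0671 M; D 0.16 mM; E 0.061 M; time 3.0 h
elm run (percent of the G and E together charged)

| time / min | J / % | X / % |
|---|---|---|
| 10.0 | 1.9 | 0.3 |
| 20.0 | 4.0 | 0.4 |
| 30.0 | 7.0 | 0.4 |
| 40.0 | 8.3 | 0.8 |
| 50.0 | 9.2 | 1.6 |
| 60.0 | 10.1 | 2.6 |
| 80.0 | 10.4 | 3.3 |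

(scatter of a reading: 0.3 percentage points)
- D is single-handed; G and E are mirror images of each other, charged as a racemate, each of them at the stated concentration
- as a solid, counted per litre of solution: L
- at the start none of L is in solution
- an excess is the difference of the two amounts in percent of their sum
- an excess is below zero if the other one leads
1. excess of J over X in the product at 20 min
2. excess of J over X in the product at 3.0 h
3. part of the G and E charged together that has reacted at 3.0 h

Early, J is made selectively; late, I took the sum as still and J and X, being mirror images, as passing into each other by a first-order racemisation that ends at zero excess. X then gains in proportion to J minus X, and the readings from 40.0 min to 80.0 min gave 40.5 min, a reading with its scatter: my excess half-life, the time in which J minus X halves at a fixed sum. From an excess of 51.8% at 80.0 min, the 2.47 half-lives up to 3.0 h left me 9.35%.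

The forecast gave 85%, 38% and 16%, reading the tail thus: “the selective catalyst seems to be degrading into a poorly selective form”. My excess at 3.0 h stood lower than its figure.

The flask gave 88.3%, 14.1% and 15.3%, with J down from 10.4% to 8.74% between 1.50 h and 3.00 h; at 3.00 h J was made, each step taken net, at 0.0904 of the rate at which it was used up.

    J ⇌ X (k = 0.00728 min⁻¹)
    Z + D + G → D + J (k = 1700 L² mol⁻² min⁻¹)
    Z + D + E → D + X (k = 8.84 L² mol⁻² min⁻¹)
    L ⇌ Z, rate k4*(cs4 - [Z]) while solid is left; crystals form when [Z] > cs4 (solubility = 49.0 mM, k = 0.0637 min⁻¹)
    Z + D → Q (k = 0.747 L mol⁻¹ min⁻¹)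

Carried from 45.8% at 1.50 h, the half-life gave this flask 9.82% at 3.0 h, against 14.1% found. In the neighbour flask, D was cut to 9.6 × 10⁻⁵ M, and by 3.0 h 9.84% had reacted. The half-life contains no D, so, assuming the elm excess at 80.0 min for the neighbour flask as well, I reckoned 9.35% again. At 3.0 h the neighbour flask stood at 14.2%, level with this flask, with J 5.62% and X 4.22%.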